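**Retrosynthetic overview**
- Last bond: the C5–O aryl ether. It is made by acid-promoted opening of a 5,8-oxygen-bridged tetrahydrochromone (6,7-diol held as a cyclic carbonate) with 6,7-dihydroxy-2-(2-phenylethyl)chromone; the carbonate is removed in the same pot.
- The catechol chromone is made from the same bridged chromone by dehydrative aromatisation, so both halves come from one intermediate.
- γ-Pyrone ring: acylketene (from benzyl bromide and methyl acetoacetate) plus the silyl enol ether of an enantioenriched 7-oxanorbornanone; the absolute configuration comes from catalytic asymmetric hydroboration of a meso 7-oxanorbornene.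
- Key step: ring expansion of a vinyl oxirane (oxirane to 2,5-dihydrofuran) converts the anti epoxide of benzene cis-dihydrodiol carbonate into that meso 7-oxanorbornene as a single diastereomer, fixing the 5,8-cis / 6,7-cis / anti array.
- Ring order: carbocycle (from the diol) → oxirane → oxygen bridge → γ-pyrone → benzo ring of the second half by aromatisation. The three building blocks each have eight non-hydrogen atoms.

Assumption: cis-cyclohexa-3,5-diene-1,2-diol, methyl acetoacetate and benzyl bromide are taken as commercial, and in step 4 the DTBM-SEGPHOS enantiomer that gives the hydroxy compound as drawn is chosen by trial.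

Locants C-5 to C-8 below follow chromone numbering.

**Step 1**
Reactants: 1 cis-cyclohexa-3,5-diene-1,2-diol [(1R,2S), meso]
Product: 2 cis-3a,7a-dihydro-1,3-benzodioxol-2-one [(3aR,7aS), meso cyclic carbonate of 1]
Conditions: CDI (1.1 equiv), THF, 0 °C to rt
Reagents that add atoms: 1,1'-carbonyldiimidazole, O=C(n1ccnc1)n1ccnc1
Why: Carbonyl transfer from CDI to the cis-1,2-diol closes the five-membered cyclic carbonate under neutral conditions that do not dehydrate the arene dihydrodiol (cyclic carbonate protection); no stereocentre changes.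

**Step 2**
Reactants: 2 cis-3a,7a-dihydro-1,3-benzodioxol-2-one
Product: 3 rac-4,5-epoxy-3a,4,5,7a-tetrahydro-1,3-benzodioxol-2-one (epoxide oxygen anti to the carbonate)
Conditions: DMDO (1.0 equiv), acetone, −20 to 0 °C
Reagents that add atoms: dimethyldioxirane, CC1(C)OO1
Why: Neutral dioxirane epoxidation of one of the two enantiotopic alkenes takes place on the face opposite the cis-fused carbonate (steric and dipole control), so the racemic mono-epoxide has its oxygen anti to the carbonate.

**Step 3**
Reactants: 3 rac-4,5-epoxy-3a,4,5,7a-tetrahydro-1,3-benzodioxol-2-one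
Product: 4 (3aR,4S,7R,7aS)-3a,4,7,7a-tetrahydro-4,7-epoxy-1,3-benzodioxol-2-one (meso; carbonate endo, anti to the oxygen bridge)
Conditions: MgI2 (10 mol %), THF, 45 °C
Reagents that add atoms: none
Why: Proposed new method: iodide opens the Mg-activated vinyl oxirane in an anti SN2′ sense at the far alkene carbon (the competing 1,2-iodohydrin only recloses to 3), and the magnesium alkoxide then displaces the now trans-1,4 allylic iodide by intramolecular SN2, so the oxirane oxygen ends up bridging the 1,4-positions on its original face (anti to the carbonate) and both enantiomers of 3 converge on meso 4, driven by release of oxirane strain; the closest known reaction is the iodide/Lewis-acid-catalysed ring expansion of 3,4-epoxybut-1-ene and other acyclic vinyl oxiranes to 2,5-dihydrofurans, which has not been shown for an endocyclic diene monoepoxide closing to a 7-oxanorbornene.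

**Step 4**
Reactants: 4 (3aR,4S,7R,7aS)-3a,4,7,7a-tetrahydro-4,7-epoxy-1,3-benzodioxol-2-one
Product: 6 (3aS,4R,5R,7S,7aR)-5-hydroxyhexahydro-4,7-epoxy-1,3-benzodioxol-2-one (5-OH exo), via exo-boronate 5 (not isolated)
Conditions: CuCl (5 mol %), DTBM-SEGPHOS (5.5 mol %, the appropriate enantiomer), NaOt-Bu (10 mol %), HBpin (1.2 equiv), toluene, 0 °C; then 30 % H2O2, aq NaHCO3, THF, 0 °C
Reagents that add atoms: pinacolborane, [H]B1OC(C)(C)C(C)(C)O1 (boron of 5); hydrogen peroxide, OO (oxygen of 6)
Why: Copper hydride-catalysed asymmetric hydroboration adds H–B across the exo face of the strained meso alkene (the endo face is blocked by the carbonate) while the chiral bisphosphine chooses between the two enantiotopic alkene carbons, which sets the carbinol centre and the absolute configuration of the whole series; C–B to C–O oxidation goes with retention.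

**Step 5**
Reactants: 6 (3aS,4R,5R,7S,7aR)-5-hydroxyhexahydro-4,7-epoxy-1,3-benzodioxol-2-one
Product: 7 (3aR,4S,7S,7aR)-hexahydro-4,7-epoxy-1,3-benzodioxole-2,5-dione
Conditions: Dess–Martin periodinane (1.3 equiv), CH2Cl2, 0 °C to rt
Reagents that add atoms: none
Why: Dess–Martin oxidation of the secondary alcohol is neutral and so avoids β-elimination of the oxygen bridge; no stereocentre is touched.

**Step 6**
Reactants: 7 (3aR,4S,7S,7aR)-hexahydro-4,7-epoxy-1,3-benzodioxole-2,5-dione
Product: 8 (3aR,4S,7S,7aR)-5-[(tert-butyldimethylsilyl)oxy]-3a,4,7,7a-tetrahydro-4,7-epoxy-1,3-benzodioxol-2-one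
Conditions: TBSOTf (1.2 equiv), Et3N (1.5 equiv), CH2Cl2, 0 °C
Reagents that add atoms: tert-butyldimethylsilyl triflate, CC(C)(C)[Si](C)(C)OS(=O)(=O)C(F)(F)F
Why: Soft enolisation (silyl triflate/amine) gives the only possible enol ether, towards the CH2 group because the other α-carbon is a bridgehead, and avoids a metal enolate that could expel the β-oxygen bridge.

**Step 7**
Reactants: 9 methyl acetoacetate; 10 benzyl bromide
Product: 12 methyl 3-oxo-5-phenylpentanoate, via dilithium dianion 11 (not isolated)
Conditions: LiN(i-Pr)2 (2.1 equiv), THF, −78 to 0 °C; then 10, 0 °C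
Reagents that add atoms: none
Why: Weiler dianion alkylation, in which the more basic terminal carbanion of the acetoacetate dianion is benzylated selectively.

**Step 8**
Reactants: 8 (3aR,4S,7S,7aR)-5-[(tert-butyldimethylsilyl)oxy]-3a,4,7,7a-tetrahydro-4,7-epoxy-1,3-benzodioxol-2-one; 12 methyl 3-oxo-5-phenylpentanoate
Product: 15 (5S,6R,7R,8S)-6,7-(carbonyldioxy)-5,8-epoxy-2-(2-phenylethyl)-5,6,7,8-tetrahydro-4H-chromen-4-one, via acylketene 13 (not isolated), via silyloxy cycloadduct 14 (not isolated)
Conditions: 12 (2 equiv, slow addition), xylenes, 140 °C, N2 sweep; then DBU (1.2 equiv), CH2Cl2, 0 °C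
Reagents that add atoms: none
Why: Thermal loss of methanol from the β-keto ester gives acylketene 13, which adds to the electron-rich silyl enol ether in a hetero-Diels–Alder sense on the exo face, and E1cB loss of silanol from 14 gives the γ-pyrone (acylketene–enol ether pyranone annulation); the four stereocentres of 8 are untouched.

**Step 9**
Reactants: 15 (5S,6R,7R,8S)-6,7-(carbonyldioxy)-5,8-epoxy-2-(2-phenylethyl)-5,6,7,8-tetrahydro-4H-chromen-4-one (the portion needed as nucleophile)
Product: 17 6,7-dihydroxy-2-(2-phenylethyl)-4H-chromen-4-one, via bridged diol 16 (not isolated)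
Conditions: K2CO3 (0.1 equiv), MeOH, 0 °C; then 2 M aq HCl, THF, 60 °C
Reagents that add atoms: none
Why: After methanolysis of the carbonate, acid opens the oxygen bridge at C-5 (cation stabilised by the pyrone ring oxygen), the resulting enol becomes the C-6 ketone and the β-hydroxyl at C-8 leaves through an arenium-type cation stabilised by the C-6 oxygen, so net loss of one water gives the 6,7-catechol (acid-catalysed dehydrative aromatisation, as in inosose-to-polyphenol dehydrations).

**Step 10**
Reactants: 15 (5S,6R,7R,8S)-6,7-(carbonyldioxy)-5,8-epoxy-2-(2-phenylethyl)-5,6,7,8-tetrahydro-4H-chromen-4-one; 17 6,7-dihydroxy-2-(2-phenylethyl)-4H-chromen-4-one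
Product: 19 (5S,6S,7R,8S)-6,7,8-trihydroxy-5-{[7-hydroxy-4-oxo-2-(2-phenylethyl)-4H-chromen-6-yl]oxy}-2-(2-phenylethyl)-5,6,7,8-tetrahydro-4H-chromen-4-one (target), via carbonate 18 (not isolated)
Conditions: 17 (2 equiv), Tf2NH (5 mol %), 4 Å MS, CH2Cl2/MeNO2 (3:1), −40 to −10 °C; then Et3N, K2CO3 (cat.), MeOH, 0 °C
Reagents that add atoms: none
Why: Brønsted acid opens the strained 1,4-epoxide at C-5 to a vinylogous oxocarbenium ion (as in ring-opening glycosylation with anhydro sugars), which is captured by the more nucleophilic, non-conjugated 6-OH of 17 on the face opposite the cis-fused carbonate, so C-5 is set trans to C-6 and the former bridge oxygen stays as the 8-OH with C-6, C-7 and C-8 unchanged; basic methanolysis then removes the carbonate.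

**Compound list**
1 | cis-cyclohexa-3,5-diene-1,2-diol [(1R,2S), meso] | O[C@H]1C=CC=C[C@H]1O | starting material
2 | cis-3a,7a-dihydro-1,3-benzodioxol-2-one [(3aR,7aS), meso] | O=C1O[C@@H]2C=CC=C[C@@H]2O1 | intermediate
3 | rac-4,5-epoxy-3a,4,5,7a-tetrahydro-1,3-benzodioxol-2-one, epoxide anti to the carbonate (one enantiomer drawn) | O=C1O[C@@H]2C=C[C@H]3O[C@H]3[C@@H]2O1 | intermediate
4 | (3aR,4S,7R,7aS)-3a,4,7,7a-tetrahydro-4,7-epoxy-1,3-benzodioxol-2-one (meso, carbonate anti to the oxygen bridge) | C1=C[C@H]2[C@H]3OC(=O)O[C@H]3[C@@H]1O2 | intermediate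
5 | 5-exo-(4,4,5,5-tetramethyl-1,3,2-dioxaborolan-2-yl)hexahydro-4,7-epoxy-1,3-benzodioxol-2-one (boron where 6 carries OH, same spatial arrangement) | CC1(C)OB(OC1(C)C)[C@@H]1C[C@H]2[C@H]3OC(=O)O[C@H]3[C@@H]1O2 | intermediate
6 | (3aS,4R,5R,7S,7aR)-5-hydroxyhexahydro-4,7-epoxy-1,3-benzodioxol-2-one (5-OH exo) | O[C@@H]1C[C@H]2[C@H]3OC(=O)O[C@H]3[C@@H]1O2 | intermediate
7 | (3aR,4S,7S,7aR)-hexahydro-4,7-epoxy-1,3-benzodioxole-2,5-dione | O=C1C[C@H]2[C@H]3OC(=O)O[C@H]3[C@@H]1O2 | intermediate
8 | (3aR,4S,7S,7aR)-5-[(tert-butyldimethylsilyl)oxy]-3a,4,7,7a-tetrahydro-4,7-epoxy-1,3-benzodioxol-2-one | CC(C)(C)[Si](C)(C)OC1=C[C@H]2[C@H]3OC(=O)O[C@H]3[C@@H]1O2 | intermediate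
9 | methyl acetoacetate | COC(=O)CC(C)=O | starting material
10 | benzyl bromide | BrCc1ccccc1 | starting material
11 | dilithium dianion of methyl acetoacetate | [Li+].[Li+].C=C([O-])C=C([O-])OC | intermediate
12 | methyl 3-oxo-5-phenylpentanoate | COC(=O)CC(=O)CCc1ccccc1 | intermediate
13 | 3-oxo-5-phenylpent-1-en-1-one (acylketene) | O=C=CC(=O)CCc1ccccc1 | intermediate
14 | 8a-[(tert-butyldimethylsilyl)oxy]-4a,8a-dihydro precursor of 15 (pyranone ring cis-fused on the exo face; 4a-H and 8a-OSi endo) | O=C1C=C(CCc2ccccc2)O[C@]2(O[Si](C)(C)C(C)(C)C)[C@H]1[C@H]3[C@H]4OC(=O)O[C@H]4[C@@H]2O3 | intermediate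
15 | (5S,6R,7R,8S)-6,7-(carbonyldioxy)-5,8-epoxy-2-(2-phenylethyl)-5,6,7,8-tetrahydro-4H-chromen-4-one | O=c1cc(CCc2ccccc2)oc2c1[C@H]3[C@H]4OC(=O)O[C@H]4[C@@H]2O3 | intermediate
16 | (5S,6S,7R,8S)-5,8-epoxy-6,7-dihydroxy-2-(2-phenylethyl)-5,6,7,8-tetrahydro-4H-chromen-4-one | O=c1cc(CCc2ccccc2)oc2c1[C@H]3[C@@H](O)[C@@H](O)[C@@H]2O3 | intermediate
17 | 6,7-dihydroxy-2-(2-phenylethyl)-4H-chromen-4-one | O=c1cc(CCc2ccccc2)oc2cc(O)c(O)cc12 | intermediate
18 | (5S,6R,7S,8S)-6,7-(carbonyldioxy)-8-hydroxy-5-{[7-hydroxy-4-oxo-2-(2-phenylethyl)-4H-chromen-6-yl]oxy}-2-(2-phenylethyl)-5,6,7,8-tetrahydro-4H-chromen-4-one | O=c1cc(CCc2ccccc2)oc2c1[C@H](Oc1cc3c(=O)cc(CCc4ccccc4)oc3cc1O)[C@H]1OC(=O)O[C@H]1[C@@H]2O | intermediate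
19 | (5S,6S,7R,8S)-6,7,8-trihydroxy-5-{[7-hydroxy-4-oxo-2-(2-phenylethyl)-4H-chromen-6-yl]oxy}-2-(2-phenylethyl)-5,6,7,8-tetrahydro-4H-chromen-4-one | O=c1cc(CCc2ccccc2)oc2c1[C@H](Oc1cc3c(=O)cc(CCc4ccccc4)oc3cc1O)[C@@H](O)[C@@H](O)[C@@H]2O | target

**Step count and risks**
Total: 10 steps. Longest linear sequence: 9 steps (steps 1–6, 8, 9, 10; step 7 is the side branch).

Most likely to fail, first: step 3, the new ring expansion. The iodo-alkoxide may eliminate and aromatise to a phenol instead of closing the bridge, or stop at the 1,2-iodohydrin. The fallback is known chemistry and a different approach: a thermal Diels–Alder reaction of furan (five non-hydrogen atoms) with vinylene carbonate (six), neat, 125 °C, sealed tube. It gives the endo adduct, which is compound 4, together with the exo adduct of furan and vinylene carbonate F1 as a by-product that is removed by crystallisation or chromatography. This fallback sets out from no numbered compound of the route (the two commercial materials take the place of 1 to 3) and comes back to the route at compound 4.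

Second: step 10, the ether-forming bridge opening. Possible failures are attack through the 7-OH or a ring carbon of 17, loss of a proton from the cation (aromatisation of 15), or poor facial control. The fallback sets out from 15 and 17 and separates activation from coupling. Acetolysis of the bridge of 15 (Ac2O, cat. H2SO4, 0 °C) gives the 5,8-diacetate of the 6,7-carbonate F8 as an isolable donor whose 8-oxygen is capped. A Helferich-type aryl ether formation of this donor with 17 (BF3·OEt2, CH2Cl2, −20 °C) then gives the 8-O-acetyl coupled carbonate F9 with loss of acetic acid. Methanolysis (K2CO3, MeOH) removes acetate and carbonate, so the fallback comes back to the route at compound 19.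

Third: step 9, the dehydrative aromatisation. The dehydration could lose the C-7 oxygen instead of the C-8 oxygen and give the 6,8-dihydroxy isomer. The fallback is an independent, classical synthesis of 17. It sets out from compound 10 together with commercial p-benzoquinone (eight non-hydrogen atoms) and methyl acetate, and comes back to the route at compound 17. Thiele–Winter acetoxylation of p-benzoquinone (Ac2O, cat. H2SO4) gives 1,2,4-triacetoxybenzene F2 in one operation. BF3·OEt2 in AcOH at 90 °C converts it into 2,4,5-trihydroxyacetophenone F3 by Fries acyl migration with loss of the other two acetyl groups. Compound 10 with K2CO3 in acetone benzylates the two non-chelated hydroxyls and gives 4,5-bis(benzyloxy)-2-hydroxyacetophenone F4 selectively. Methyl 3-phenylpropanoate F5 is made from 10 and the lithium enolate of methyl acetate (LiN(i-Pr)2, THF, −78 °C). Claisen condensation of F4 with F5 (NaH, THF, reflux) gives 1-[4,5-bis(benzyloxy)-2-hydroxyphenyl]-5-phenylpentane-1,3-dione F6 as the diketone. HCl in AcOH closes it to 6,7-bis(benzyloxy)-2-(2-phenylethyl)-4H-chromen-4-one F7 by cyclodehydration, and H2 over Pd/C then removes both benzyl groups to give 17.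

**Further compounds**
F1 | step 3 | exo adduct of furan and vinylene carbonate: 3a,4,7,7a-tetrahydro-4,7-epoxy-1,3-benzodioxol-2-one with the carbonate syn to the oxygen bridge (meso) | C1=C[C@H]2[C@@H]3OC(=O)O[C@@H]3[C@@H]1O2
F2 | step 9 | 1,2,4-triacetoxybenzene | CC(=O)Oc1ccc(OC(C)=O)c(OC(C)=O)c1
F3 | step 9 | 2,4,5-trihydroxyacetophenone | CC(=O)c1cc(O)c(O)cc1O
F4 | step 9 | 4,5-bis(benzyloxy)-2-hydroxyacetophenone | CC(=O)c1cc(OCc2ccccc2)c(OCc2ccccc2)cc1O
F5 | step 9 | methyl 3-phenylpropanoate | COC(=O)CCc1ccccc1
F6 | step 9 | 1-[4,5-bis(benzyloxy)-2-hydroxyphenyl]-5-phenylpentane-1,3-dione | O=C(CC(=O)CCc1ccccc1)c1cc(OCc2ccccc2)c(OCc2ccccc2)cc1O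
F7 | step 9 | 6,7-bis(benzyloxy)-2-(2-phenylethyl)-4H-chromen-4-one | O=c1cc(CCc2ccccc2)oc2cc(OCc3ccccc3)c(OCc3ccccc3)cc12
F8 | step 10 | 5,8-diacetate of the 6,7-carbonate: (5S,6R,7R,8S)-5,8-diacetoxy-6,7-(carbonyldioxy)-2-(2-phenylethyl)-5,6,7,8-tetrahydro-4H-chromen-4-one (5,6-trans epimer drawn; the C-5 epimer serves equally) | O=c1cc(CCc2ccccc2)oc2c1[C@H](OC(C)=O)[C@H]1OC(=O)O[C@H]1[C@@H]2OC(C)=O
F9 | step 10 | 8-O-acetyl coupled carbonate (8-O-acetyl derivative of 18, same arrangement in space at C-5 to C-8) | O=c1cc(CCc2ccccc2)oc2c1[C@H](Oc1cc3c(=O)cc(CCc4ccccc4)oc3cc1O)[C@H]1OC(=O)O[C@H]1[C@@H]2OC(C)=O
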